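**Two runs.** Saturday's run, with 1.4 equiv of partner, stands at 25.4 % left-handed and 8.7 % right-handed product after 80.0 min; Thursday's run, with 1.9 equiv, stands at 32.2 % and 11.9 %. From these I must choose the partner charge for the next portion of substrate.

| setting | Saturday's | Thursday's | spring | midnight |
|---|---|---|---|---|
| left-handed substrate | 1.1 M | 1.1 M | 1.1 M | 1.1 M |
| right-handed substrate | 1.1 M | 1.1 M | 1.1 M | 1.1 M |
| partner | 1.4 equiv | 1.9 equiv | 1.10 equiv | 1.70 equiv |
| free catalyst | 5 mol% | 5 mol% | 5 mol% | 5 mol% |
| impurity | 42 mM | 42 mM | 42 mM | 42 mM |
| remark | run made earlier | run made earlier |  |  |
| time |  |  | 2.5 h | 2.5 h |

| run | time / min | left-handed product / % | right-handed product / % |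
|---|---|---|---|
| Saturday's | 15.0 | 13.8 | 1.9 |
| Saturday's | 30.0 | 18.7 | 5.6 |
| Saturday's | 50.0 | 22.6 | 7.3 |
| Saturday's | 60.0 | 26.2 | 6.8 |
| Saturday's | 80.0 | 25.4 | 8.7 |
| Thursday's | 15.0 | 16.5 | 5.4 |
| Thursday's | 30.0 | 24.2 | 7.3 |
| Thursday's | 50.0 | 28.0 | 10.1 |
| Thursday's | 60.0 | 29.8 | 10.5 |
| Thursday's | 80.0 | 32.2 | 11.9 |

(standard deviation of a reading: 1 percentage point)

- free catalyst is single-handed; left-handed substrate and right-handed substrate are mirror images of each other, charged as a racemate, each of them at the stated concentration
- what was read earlier has a scatter of 1 percentage point, one standard deviation
- what may be going on: free catalyst + left-handed substrate <-> catalyst intermediate A; free catalyst + right-handed substrate <-> catalyst intermediate B; partner + catalyst intermediate A -> free catalyst + left-handed product; partner + catalyst intermediate B -> free catalyst + right-handed product; left-handed substrate <-> right-handed substrate; 2 partner -> self-condensation product; free catalyst + impurity -> spent catalyst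
- an excess is the difference of the two amounts in percent of their sum
- an excess is below zero if the other one leads

- which of the two ends with the higher excess of left-handed product over right-handed product in the product ("neither" if they lie within 2 percentage points) (spring / midnight / neither)
- excess of left-handed product over right-handed product in the product at the end, spring
- excess of left-handed product over right-handed product in the product at the end, midnight

**The number.** Each substrate is half of the charge, so twice a product reading is the fraction of that substrate's own charge turned into product. I take the logarithm of the left-handed fraction not yet product over that of the right-handed one, the selectivity factor s 3.80. Thursday's last reading gives 3.80 and Saturday's gives 3.71, which is close for readings with a scatter of 1 percentage point. So I expect partner to set how far a flask goes while s stays put, and the right-handed fraction remaining is then the left-handed one raised to the power 1/s.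

**My reckoning.** I scale Saturday's last left-handed reading to spring and Thursday's to midnight by their partner charges, then stretch both once by the factor 1.15 that Thursday's run grew over its last 30.0 min, which is a rough step. That leaves a left-handed fraction of 0.541 in spring and 0.337 in midnight. With s the right-handed fractions are 0.851 and 0.751, so the excess is 50.9 % in spring and 45.4 % in midnight. That gap clears the margin of 2 points, so I would charge spring.

**The forecast.** It names spring, with 53 % against 47 %: “Less partner, less conversion, higher excess”. My two figures lie slightly lower, in the same order.

**The flasks.** Spring gives 52.5 % and midnight 46.2 %, so spring leads.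

    free catalyst + left-handed substrate ⇌ catalyst intermediate A (K = 0.816 /M, k = 8.56 /M/min)
    free catalyst + right-handed substrate ⇌ catalyst intermediate B (K = 0.470 /M, k = 7.22 /M/min)
    partner + catalyst intermediate A → free catalyst + left-handed product (k = 1.23 /M/min)
    partner + catalyst intermediate B → free catalyst + right-handed product (k = 0.476 /M/min)
    left-handed substrate ⇌ right-handed substrate (k = 2.20 × 10⁻⁴ /min)
    2 partner → self-condensation product (k = 0.00116 /M/min)
    free catalyst + impurity → spent catalyst (k = 3.49 /M/min)

**Why it held.** The end products give s of 4.25 in spring and 4.16 in midnight, so these flasks differ in how far they went: the extra partner in midnight accounts for the gap of 6.3 points to spring. Spring also has a dying catalyst, which s does not hold: it ends with 75.8 % of its catalyst charge as spent catalyst, while its neighbour, the same flask with 20 mol% of free catalyst, ends with 19.1 % of its own. Yet that neighbour's products give s of 4.22, and going further, it ends at an excess of 44.2 %.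

(The numbers in the tables were generated by integration for an exercise.)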